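Neither earlier run can be read at the asked time, because both stop at 60.0 s, short of it, and neither has the reagent of ochre or teal.

| flask | substrate | reagent | remark | time |
|---|---|---|---|---|
| midnight | 2 mM | 3.6 mM | run made earlier |  |
| autumn | 2 mM | 8.1 mM | run made earlier |  |
| ochre | 2.0 mM | 10.0 mM |  | 2.0 min |
| teal | 2.0 mM | 5.00 mM |  | 2.0 min |

| run | time / s | substrate / % | target / % |
|---|---|---|---|
| midnight | 10.0 | 91.0 | 0.4 |
| midnight | 15.0 | 86.9 | 0.1 |
| midnight | 25.0 | 78.8 | 1.1 |
| midnight | 40.0 | 69.6 | 3.3 |
| midnight | 50.0 | 64.9 | 3.6 |
| midnight | 60.0 | 60.1 | 5.3 |
| autumn | 10.0 | 80.9 | 0.4 |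
| autumn | 12.0 | 77.1 | 0.6 |
| autumn | 15.0 | 73.2 | 1.0 |
| autumn | 25.0 | 60.6 | 2.8 |
| autumn | 40.0 | 47.1 | 5.7 |
| autumn | 60.0 | 35.3 | 10.8 |

(standard deviation of a reading: 0.3 percentage points)

- for by-product the idle adduct is counted in
- steps thought possible: intermediate -> target; substrate + by-product <-> idle adduct; substrate + reagent -> intermediate + by-product
- what has gone from substrate into another species counts as reacted, even if it can come back

* part of the substrate that has reacted at the end, ochre
* part of the substrate that has reacted at the end, teal
* what raising the concentration of reagent from its lowest to its highest value here does to the part of the substrate that has reacted (changes below 5 percentage points count as none) (it falls / no change / it rises)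

Idle adduct counts as reacted, so the part reacted is the charge minus the substrate column. We multiply reagent charged by time and call this the exposure, for teal 600 mM·s and for ochre 1200 mM·s. Substrate is the limiting reagent (2 mM against 8.1 mM in autumn), so reagent is treated as roughly constant, a pseudo-first-order picture. Sorted by exposure, the runs give this substrate left:

- midnight, 90.0 mM·s: 78.8%; autumn, 97.2 mM·s: 77.1%
- midnight, 216 mM·s: 60.1%; autumn, 202 mM·s: 60.6%
- autumn, 324 mM·s: 47.1%
- autumn, 486 mM·s: 35.3%

The first two rows pair up: at like exposure, the two runs stand close together despite 2.25 times the reagent. The last two rows show the slowing. The log fall per exposure is 0.00262 mM⁻¹ s⁻¹ at autumn's first reading, but 0.00178 mM⁻¹ s⁻¹ between its last two.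

We join the ends by carrying that late slope on from autumn's last reading. Teal then keeps 28.8% and ochre 9.90%, so we commit to 71.2% reacted for teal and 90.1% for ochre, a rise of 19 percentage points.

The forecast gives 89% for ochre, 68% for teal, and it rises, below ours on both, holding that “substrate loss is first order in reagent”.

The flasks give 85.5% for ochre and 68.8% for teal, and it rises by 17 points.

    intermediate → target (k = 0.00770 s⁻¹)
    substrate + by-product ⇌ idle adduct, settled at all times (K = 930 M⁻¹)
    substrate + reagent → intermediate + by-product (k = 1.70 M⁻¹ s⁻¹)

From autumn's last reading out to teal's exposure, the log fall per exposure comes to 0.00108 mM⁻¹ s⁻¹, less than the late slope we carried. In teal at 2.00 min, the step from substrate and reagent gives reagent a half-life of 11 min against 1.7 min for substrate. Teal read at 50 s has an exposure of 250 mM·s, between the second and third rows; interpolating the log there gives 54.9% substrate left, and that flask holds 55.3%.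

The readings were generated by integration with constants of no real substance; noise was put on by code.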